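**Retrosynthetic overview**

1. Decalin locants used below: C1 = CH with the propanoic acid chain, C2 = isopropylidene carbon, C4a = ring-fusion CH, C5 = quaternary C (CH3, CH2Ar), C6 = CH(CH3), C8a = ring-fusion C with the angular CH3; ring A = C1–C4/C4a/C8a, ring B = C4a–C8a. End game: acetylation of the unhindered phenol ⇐ hydroquinone (CAN, dithionite) ⇐ acid ⇐ C2 isopropylidene from a C2 ketone and acetone (McMurry).
2. Key disconnection C1–C8a (closes ring A). Enabling feature: the methyl-bearing quaternary ring-fusion carbon C8a is bonded directly to C1, and C1 is α to C2; with C2 as a ketone and a temporary CO2Me on C1, C1 is the enol carbon of a β-keto ester and C8a the tertiary cation from an exocyclic methylene on ring B.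
3. One flask: Roskamp homologation of an aldehyde to that β-keto ester, then SnCl4 cation–enol closure. This gives the C1–C8a bond, ring A, the angular methyl (from =CH2), the quaternary C8a with trans fusion, and the handle on C1 for the chain (acrylate Michael addition, Krapcho removal of the temporary ester).
4. Ring B precursor: (S)-4-methylcyclohex-2-enone → 3-arylmethyl enone (Cu-catalysed benzyl Grignard addition, Saegusa–Ito) → Me2CuLi anti to the C6 methyl (sets C5), propargylation anti to the arylmethyl group (sets C4a) → ketone methylenation, alkyne hydroboration to the aldehyde.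
5. Order of rings: arene (purchased, elaborated to the benzylic chloride) → ring B (organocatalytic Michael/aldol) → ring A (key step).

Key step: step 12

Notation: Ar = 2,5-dimethoxy-3-methylphenyl.
Assumption: the (R)-diphenylprolinol methyl ether catalyst is taken to give (S)-8 (attack on the enamine face remote from the diarylmethyl group); if the sense is the opposite, the enantiomeric catalyst is used and nothing else changes.

**Route**

Step 1
Reactants: 1 4-methoxy-2-methylphenol
Product: 2 2-hydroxy-5-methoxy-3-methylbenzaldehyde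
Conditions: MgCl2, Et3N, (CH2O)n, MeCN, reflux; aq. HCl
Reagents that add atoms: formaldehyde (as paraformaldehyde), C=O
Why: Magnesium-phenoxide-directed ortho-formylation (Casnati–Skattebøl) should deliver the aldehyde at the only free ortho position, the hydroxymethyl stage being oxidised by hydride transfer to a second formaldehyde.

Step 2
Reactants: 2 2-hydroxy-5-methoxy-3-methylbenzaldehyde
Product: 3 2,5-dimethoxy-3-methylbenzaldehyde
Conditions: MeI, K2CO3, DMF, rt
Reagents that add atoms: iodomethane, CI
Why: Williamson O-methylation of the phenoxide should be clean because no other acidic site is present.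

Step 3
Reactants: 3 2,5-dimethoxy-3-methylbenzaldehyde
Product: 4 (2,5-dimethoxy-3-methylphenyl)methanol
Conditions: NaBH4, MeOH, 0 °C
Reagents that add atoms: none
Why: Borohydride reduction of an aryl aldehyde to the benzylic alcohol.

Step 4
Reactants: 4 (2,5-dimethoxy-3-methylphenyl)methanol
Product: 5 1-(chloromethyl)-2,5-dimethoxy-3-methylbenzene
Conditions: SOCl2, CH2Cl2, 0 °C → rt
Reagents that add atoms: thionyl chloride, O=S(Cl)Cl
Why: Chlorination of an electron-rich benzylic alcohol via the chlorosulfite should be fast; the chloride is used without storage.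

Step 5
Reactants: 6 propanal; 7 but-3-en-2-one
Product: 8 (S)-2-methyl-5-oxohexanal
Conditions: (R)-2-(methoxydiphenylmethyl)pyrrolidine (5 mol%), ethyl 3,4-dihydroxybenzoate (20 mol%), neat, 4 °C
Reagents that add atoms: none
Why: Enamine-catalysed asymmetric Michael addition; the diarylmethyl group of the catalyst shields one enamine face and thereby sets the methyl-bearing stereocentre (later C6).

Step 6
Reactants: 8 (S)-2-methyl-5-oxohexanal
Product: 9 (S)-4-methylcyclohex-2-en-1-one
Conditions: LiOH·H2O (cat.), i-PrOH, rt
Reagents that add atoms: none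
Why: Intramolecular aldol condensation of the methyl ketone onto the aldehyde (the only six-membered mode); mild base should preserve the stereocentre, which ends γ to the carbonyl.

Step 7
Reactants: 5 1-(chloromethyl)-2,5-dimethoxy-3-methylbenzene; 9 (S)-4-methylcyclohex-2-en-1-one
Product: 11 (4S)-3-(ArCH2)-4-methyl-1-(trimethylsilyloxy)cyclohexene (3,4-trans), via benzylic Grignard reagent 10 (not isolated)
Conditions: Mg, THF, 0 °C; then 9, CuBr·SMe2 (10 mol%), TMSCl, DMPU, THF, –78 °C
Reagents that add atoms: chlorotrimethylsilane, C[Si](C)(C)Cl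
Why: Copper-catalysed, TMSCl-accelerated conjugate addition of a benzylic Grignard reagent with trapping of the enolate as its silyl enol ether; addition anti to the C4 methyl is expected but this centre is erased in step 8.

Step 8
Reactants: 11 (4S)-3-(ArCH2)-4-methyl-1-(trimethylsilyloxy)cyclohexene
Product: 12 (S)-3-(ArCH2)-4-methylcyclohex-2-en-1-one
Conditions: Pd(OAc)2 (1.05 equiv), MeCN, rt
Reagents that add atoms: none
Why: Saegusa–Ito oxidation; the palladium enolate can only β-eliminate the C3 hydrogen, which gives the 3-substituted enone and leaves the C4 stereocentre untouched.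

Step 9
Reactants: 12 (S)-3-(ArCH2)-4-methylcyclohex-2-en-1-one
Product: 14 (2R,3S,4S)-3-(ArCH2)-3,4-dimethyl-2-(prop-2-yn-1-yl)cyclohexan-1-one, via lithium enolate 13 (not isolated)
Conditions: Me2CuLi (from MeLi, CuI), Et2O, –20 → 0 °C; then propargyl bromide, HMPA, THF, –40 °C → rt
Reagents that add atoms: lithium dimethylcuprate, [Li+].C[Cu-]C; 3-bromoprop-1-yne, C#CCBr
Why: Cuprate conjugate addition anti to the pseudoaxial C4 methyl sets the quaternary carbon (new methyl trans to the C4 methyl, ArCH2 cis), and the regiospecific enolate is alkylated on the face away from the ArCH2 group and the C4 methyl, which sets the future C4a.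

Step 10
Reactants: 14 (2R,3S,4S)-3-(ArCH2)-3,4-dimethyl-2-(prop-2-yn-1-yl)cyclohexan-1-one
Product: 15 the 1-methylidene analogue of 14 (exocyclic C=CH2 in place of C=O)
Conditions: Zn, CH2Br2, TiCl4, THF/CH2Cl2, 0 °C → rt
Reagents that add atoms: dibromomethane, BrCBr
Why: Takai–Lombardo methylenation; the non-basic gem-dimetallic reagent should methylenate the hindered ketone without epimerising the adjacent stereocentre, which becomes configurationally fixed here.

Step 11
Reactants: 15 the 1-methylidene analogue of 14
Product: 17 3-[(1S,5S,6S)-6-(ArCH2)-5,6-dimethyl-2-methylidenecyclohexyl]propanal, via alkenylborane 16 (not isolated)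
Conditions: Sia2BH (from BH3·THF, 2-methylbut-2-ene), THF, 0 °C; then H2O2, pH 7 buffer
Reagents that add atoms: hydrogen peroxide, OO
Why: Anti-Markovnikov hydroboration of the terminal alkyne with a bulky dialkylborane (much faster than attack on the hindered 1,1-disubstituted alkene) and oxidation of the alkenylborane give the aldehyde.

Step 12
Reactants: 17 3-[(1S,5S,6S)-6-(ArCH2)-5,6-dimethyl-2-methylidenecyclohexyl]propanal; 18 methyl diazoacetate
Product: 21 methyl trans-5-(ArCH2)-5,6,8a-trimethyl-2-oxodecahydronaphthalene-1-carboxylate (ester equatorial), via β-keto ester 19 (not isolated), via tertiary carbocation 20 (not isolated)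
Conditions: SnCl2 (10 mol%), CH2Cl2, rt, until N2 evolution ends; then SnCl4 (2 equiv), –78 → 0 °C; aq. NaHCO3
Reagents that add atoms: none
Why: SnCl2 first catalyses the Roskamp homologation of 17 (addition of the diazo carbon, 1,2-hydride shift, loss of N2) to β-keto ester 19; SnCl4 then forms the chlorotin enolate with release of HCl, which protonates the exocyclic methylene at CH2 to the tertiary cation 20 (the new CH3 is the angular methyl), and the enol carbon bonds to it, making C1–C8a. The closest known reaction type is the SnCl4-promoted, β-keto-ester-terminated cation–olefin cyclization, specifically its second ring closure through a monocyclic 1-methylcyclohexyl cation to trans-decalin β-keto esters of the drimane type. The one ring formed (ring A) closes in a six-membered enol-endo mode: both enol carbons lie inside the new ring and the cation carbon is the sixth atom, through a chair-like transition state. C8a is controlled by the substrate: the equatorial side chain on C4a attacks the chair cation from the equatorial side while the axial face is shielded by the axial C5 methyl, so the new methyl becomes axial and the fusion trans; C1 is set by equilibration of the enolisable β-keto ester to the equatorial ester. The step needs C- over O-alkylation and must beat Friedel–Crafts (Grewe-type) capture by the dimethoxyarene, hydride shift and Prins reaction. O-alkylation is reversible under SnCl4; the tin enolate is far more nucleophilic than the arene and reaches the cation in a strain-free fused chair, whereas the arene needs the ring-flipped conformer and a bridged transition state; chelation as the tin enolate removes the ketone as a Prins acceptor.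

Step 13
Reactants: 21 methyl trans-5-(ArCH2)-5,6,8a-trimethyl-2-oxodecahydronaphthalene-1-carboxylate; 22 methyl acrylate
Product: 23 methyl 1-(3-methoxy-3-oxopropyl)-5-(ArCH2)-5,6,8a-trimethyl-2-oxodecahydronaphthalene-1-carboxylate
Conditions: Cs2CO3 (0.2 equiv), MeCN, rt
Reagents that add atoms: none
Why: Base-catalysed Michael addition of the cyclic β-keto ester; the temporary ester fixes C1 as the only nucleophilic site and attack should occur on the face anti to the angular methyl (this configuration is of no consequence).

Step 14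
Reactants: 23 methyl 1-(3-methoxy-3-oxopropyl)-5-(ArCH2)-5,6,8a-trimethyl-2-oxodecahydronaphthalene-1-carboxylate
Product: 24 methyl 3-[trans-5-(ArCH2)-5,6,8a-trimethyl-2-oxodecahydronaphthalen-1-yl]propanoate (chain equatorial, configuration as in the target)
Conditions: LiCl, H2O (2 equiv), DMSO, 150 °C
Reagents that add atoms: none
Why: Krapcho dealkoxycarbonylation removes only the ketone-activated ester (chloride attack at its methyl, decarboxylation), and protonation under equilibrating conditions places the C1 chain equatorial, cis to the angular methyl.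

Step 15
Reactants: 24 methyl 3-[trans-5-(ArCH2)-5,6,8a-trimethyl-2-oxodecahydronaphthalen-1-yl]propanoate; 25 acetone
Product: 26 methyl 3-[trans-5-(ArCH2)-5,6,8a-trimethyl-2-(propan-2-ylidene)decahydronaphthalen-1-yl]propanoate
Conditions: TiCl4, Zn, pyridine, THF, reflux; slow addition of 24 and acetone (10 equiv)
Reagents that add atoms: none
Why: Mixed McMurry coupling with excess acetone (pinacol-type coupling on low-valent titanium, then deoxygenation) places the tetrasubstituted double bond unambiguously at the former carbonyl carbon; the equatorial C1 epimer is the less hindered one and should be retained.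

Step 16
Reactants: 26 methyl 3-[trans-5-(ArCH2)-5,6,8a-trimethyl-2-(propan-2-ylidene)decahydronaphthalen-1-yl]propanoate
Product: 27 3-[trans-5-(ArCH2)-5,6,8a-trimethyl-2-(propan-2-ylidene)decahydronaphthalen-1-yl]propanoic acid
Conditions: LiOH, THF/MeOH/H2O, 40 °C; cold dilute HCl to pH 4
Reagents that add atoms: lithium hydroxide, [Li+].[OH-]
Why: Saponification of an unhindered methyl ester; brief cold acidification should avoid protonation of the tetrasubstituted alkene.

Step 17
Reactants: 27 3-[trans-5-(ArCH2)-5,6,8a-trimethyl-2-(propan-2-ylidene)decahydronaphthalen-1-yl]propanoic acid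
Product: 29 the corresponding 2,5-dihydroxy-3-methylbenzyl compound (hydroquinone acid), via benzoquinone 28 (not isolated)
Conditions: CAN (2.5 equiv), MeCN/H2O, 0 °C, minutes; then aq. Na2S2O4, EtOAc
Reagents that add atoms: water, O
Why: Oxidative demethylation of the 1,4-dimethoxyarene by CAN to the p-quinone (aryl–oxygen cleavage, oxygens from water), then dithionite reduction; short contact at 0 °C should spare the alkene.

Step 18
Reactants: 29 hydroquinone acid
Product: 30 3-[(1S,4aR,5S,6S,8aR)-5-[(5-acetoxy-2-hydroxy-3-methylphenyl)methyl]-5,6,8a-trimethyl-2-(propan-2-ylidene)decahydronaphthalen-1-yl]propanoic acid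
Conditions: Ac2O (1.05 equiv), pyridine, CH2Cl2, –10 °C; aq. NaHCO3 work-up
Reagents that add atoms: acetic anhydride, CC(=O)OC(C)=O
Why: Sterically differentiated acylation: the phenol flanked by the methyl and the benzylic CH2 is shielded, the other has two ortho hydrogens, and any mixed anhydride of the acid is hydrolysed on work-up.

**Compound list**

1 | 4-methoxy-2-methylphenol | COc1ccc(O)c(C)c1 | starting material
2 | 2-hydroxy-5-methoxy-3-methylbenzaldehyde | COc1cc(C)c(O)c(C=O)c1 | intermediate
3 | 2,5-dimethoxy-3-methylbenzaldehyde | COc1cc(C)c(OC)c(C=O)c1 | intermediate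
4 | (2,5-dimethoxy-3-methylphenyl)methanol | COc1cc(C)c(OC)c(CO)c1 | intermediate
5 | 1-(chloromethyl)-2,5-dimethoxy-3-methylbenzene | COc1cc(C)c(OC)c(CCl)c1 | intermediate
6 | propanal | CCC=O | starting material
7 | but-3-en-2-one | CC(=O)C=C | starting material
8 | (S)-2-methyl-5-oxohexanal | O=C[C@@H](C)CCC(C)=O | intermediate
9 | (S)-4-methylcyclohex-2-en-1-one | C[C@@H]1C=CC(=O)CC1 | intermediate
10 | (2,5-dimethoxy-3-methylbenzyl)magnesium chloride | COc1cc(C)c(OC)c(C[Mg]Cl)c1 | intermediate
11 | (4S)-3-(ArCH2)-4-methyl-1-(trimethylsilyloxy)cyclohexene, 3,4-trans | COc1cc(C)c(OC)c(C[C@H]2C=C(O[Si](C)(C)C)CC[C@@H]2C)c1 | intermediate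
12 | (S)-3-(ArCH2)-4-methylcyclohex-2-en-1-one | COc1cc(C)c(OC)c(CC2=CC(=O)CC[C@@H]2C)c1 | intermediate
13 | lithium enolate of (4S)-3-(ArCH2)-3,4-dimethylcyclohexanone (methyls trans) | COc1cc(C)c(OC)c(C[C@]2(C)C=C(O[Li])CC[C@@H]2C)c1 | intermediate
14 | (2R,3S,4S)-3-(ArCH2)-3,4-dimethyl-2-(prop-2-yn-1-yl)cyclohexan-1-one (propargyl trans to ArCH2) | COc1cc(C)c(OC)c(C[C@]2(C)[C@@H](CC#C)C(=O)CC[C@@H]2C)c1 | intermediate
15 | 1-methylidene analogue of 14 | COc1cc(C)c(OC)c(C[C@]2(C)[C@@H](CC#C)C(=C)CC[C@@H]2C)c1 | intermediate
16 | (E)-alkenyl(disiamyl)borane from 15 | COc1cc(C)c(OC)c(C[C@]2(C)[C@@H](C/C=C/B(C(C)C(C)C)C(C)C(C)C)C(=C)CC[C@@H]2C)c1 | intermediate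
17 | 3-[(1S,5S,6S)-6-(ArCH2)-5,6-dimethyl-2-methylidenecyclohexyl]propanal | COc1cc(C)c(OC)c(C[C@]2(C)[C@@H](CCC=O)C(=C)CC[C@@H]2C)c1 | intermediate
18 | methyl diazoacetate | COC(=O)C=[N+]=[N-] | starting material
19 | methyl 5-[(1S,5S,6S)-6-(ArCH2)-5,6-dimethyl-2-methylidenecyclohexyl]-3-oxopentanoate | COc1cc(C)c(OC)c(C[C@]2(C)[C@@H](CCC(=O)CC(=O)OC)C(=C)CC[C@@H]2C)c1 | intermediate
20 | tertiary 1-methylcyclohexyl cation derived from 19 | COc1cc(C)c(OC)c(C[C@]2(C)[C@@H](CCC(=O)CC(=O)OC)[C+](C)CC[C@@H]2C)c1 | intermediate
21 | methyl trans-5-(ArCH2)-5,6,8a-trimethyl-2-oxodecahydronaphthalene-1-carboxylate, ester equatorial | COc1cc(C)c(OC)c(C[C@]2(C)[C@H]3CCC(=O)[C@@H](C(=O)OC)[C@]3(C)CC[C@@H]2C)c1 | intermediate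
22 | methyl acrylate | COC(=O)C=C | starting material
23 | Michael adduct, C1 quaternary (propanoate chain axial expected) | COc1cc(C)c(OC)c(C[C@]2(C)[C@H]3CCC(=O)[C@@](CCC(=O)OC)(C(=O)OC)[C@]3(C)CC[C@@H]2C)c1 | intermediate
24 | keto ester, C1 chain equatorial | COc1cc(C)c(OC)c(C[C@]2(C)[C@H]3CCC(=O)[C@@H](CCC(=O)OC)[C@]3(C)CC[C@@H]2C)c1 | intermediate
25 | acetone | CC(C)=O | starting material
26 | isopropylidene methyl ester | COc1cc(C)c(OC)c(C[C@]2(C)[C@H]3CCC(=C(C)C)[C@@H](CCC(=O)OC)[C@]3(C)CC[C@@H]2C)c1 | intermediate
27 | isopropylidene acid, hydroquinone dimethyl ether | COc1cc(C)c(OC)c(C[C@]2(C)[C@H]3CCC(=C(C)C)[C@@H](CCC(=O)O)[C@]3(C)CC[C@@H]2C)c1 | intermediate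
28 | 2-methyl-6-substituted 1,4-benzoquinone acid | CC1=CC(=O)C=C(C[C@]2(C)[C@H]3CCC(=C(C)C)[C@@H](CCC(=O)O)[C@]3(C)CC[C@@H]2C)C1=O | intermediate
29 | hydroquinone acid | Cc1cc(O)cc(C[C@]2(C)[C@H]3CCC(=C(C)C)[C@@H](CCC(=O)O)[C@]3(C)CC[C@@H]2C)c1O | intermediate
30 | 3-[(1S,4aR,5S,6S,8aR)-5-[(5-acetoxy-2-hydroxy-3-methylphenyl)methyl]-5,6,8a-trimethyl-2-(propan-2-ylidene)decahydronaphthalen-1-yl]propanoic acid | CC(=O)Oc1cc(C)c(O)c(C[C@]2(C)[C@H]3CCC(=C(C)C)[C@@H](CCC(=O)O)[C@]3(C)CC[C@@H]2C)c1 | target

**Step count and risks**

Total steps: 18. Longest linear sequence: 16 (steps 1–4, then 7–18).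

Step 12 (key step). What may go wrong: capture of the tertiary cation by the electron-rich arene through the ring-flipped conformer (bridged Friedel–Crafts closure), closure to the cis-fused ring, or ene/Prins reaction of the aldehyde before homologation is complete. The fallback sets out from 17 and comes back at 21. The Roskamp homologation alone (SnCl2 cat.) is run with isolation of β-keto ester 19. Regitz diazo transfer (p-ABSA, Et3N, MeCN) gives methyl 2-diazo-5-[(1S,5S,6S)-6-(ArCH2)-5,6-dimethyl-2-methylidenecyclohexyl]-3-oxopentanoate F1. Rh2(OAc)4-catalysed intramolecular cyclopropanation of the exocyclic methylene then forms the C1–C8a bond through a neutral carbenoid, with no cation and therefore no arene capture, and gives the cyclopropane-fused keto ester F2. Reductive opening of this doubly activated cyclopropane with SmI2 (THF/MeOH) should cleave the exocyclic C1–CH2 bond, the one best aligned with the ketone π system, which turns the CH2 into the angular methyl and gives 21.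

Step 13. What may go wrong: slow C–C bond formation at C1 next to the quaternary C8a, reversal of the Michael addition, or O-alkylation. The fallback sets out from 21 and comes back at 24. Transesterification with allyl alcohol (DMAP, toluene, reflux) gives the allyl β-keto ester F3. Pd(PPh3)4-catalysed decarboxylative allylation (Tsuji–Trost type) then puts an allyl group on C1 regiospecifically without building a quaternary carbon, giving the 1-allyl-2-decalone F4. Hydroboration of its only alkene (9-BBN; NaOH, H2O2) gives the 3-hydroxypropyl ketone F5. Oxidation (TEMPO, PhI(OAc)2, aq. MeCN) gives the keto acid F6, and esterification with TMSCHN2 gives 24.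

Step 15. What may go wrong: poor cross-coupling at the hindered ketone (arrest at the pinacol stage, simple reduction) or attack of the low-valent titanium on the ester. The fallback sets out from 24 and comes back at 26 by a Krief–Reich olefination. Addition of 2-lithio-2-(methylseleno)propane (from 2,2-bis(methylseleno)propane and n-BuLi, CeCl3, THF, –78 °C) to the ketone from the equatorial side gives the β-hydroxy selenide F7. MsCl and Et3N (CH2Cl2, 0 °C) should then remove hydroxyl and selenium through a seleniranium ion, fixing the double bond between C2 and the former carbanion carbon, and give 26.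

Further compounds
F1 | step 12 | methyl 2-diazo-5-[(1S,5S,6S)-6-(ArCH2)-5,6-dimethyl-2-methylidenecyclohexyl]-3-oxopentanoate | COc1cc(C)c(OC)c(C[C@]2(C)[C@@H](CCC(=O)C(=[N+]=[N-])C(=O)OC)C(=C)CC[C@@H]2C)c1
F2 | step 12 | cyclopropane-fused keto ester (C1–C8a and C1–CH2 bonds, CH2 on the face of the future angular methyl) | COc1cc(C)c(OC)c(C[C@]2(C)[C@H]3CCC(=O)[C@@]4(C(=O)OC)C[C@@]34CC[C@@H]2C)c1
F3 | step 13 | allyl trans-5-(ArCH2)-5,6,8a-trimethyl-2-oxodecahydronaphthalene-1-carboxylate | COc1cc(C)c(OC)c(C[C@]2(C)[C@H]3CCC(=O)[C@@H](C(=O)OCC=C)[C@]3(C)CC[C@@H]2C)c1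
F4 | step 13 | trans-1-allyl-5-(ArCH2)-5,6,8a-trimethyldecahydronaphthalen-2-one (allyl equatorial) | COc1cc(C)c(OC)c(C[C@]2(C)[C@H]3CCC(=O)[C@@H](CC=C)[C@]3(C)CC[C@@H]2C)c1
F5 | step 13 | trans-1-(3-hydroxypropyl)-5-(ArCH2)-5,6,8a-trimethyldecahydronaphthalen-2-one | COc1cc(C)c(OC)c(C[C@]2(C)[C@H]3CCC(=O)[C@@H](CCCO)[C@]3(C)CC[C@@H]2C)c1
F6 | step 13 | 3-[trans-5-(ArCH2)-5,6,8a-trimethyl-2-oxodecahydronaphthalen-1-yl]propanoic acid | COc1cc(C)c(OC)c(C[C@]2(C)[C@H]3CCC(=O)[C@@H](CCC(=O)O)[C@]3(C)CC[C@@H]2C)c1
F7 | step 15 | β-hydroxy selenide: C2 carries axial OH and equatorial 2-(methylseleno)propan-2-yl | COc1cc(C)c(OC)c(C[C@]2(C)[C@H]3CC[C@](O)(C(C)(C)[Se]C)[C@@H](CCC(=O)OC)[C@]3(C)CC[C@@H]2C)c1
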